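**Plan**
- Retrosynthesis: the C12=C13 alkene is cut first (Wittig with a succinimide ylide), then the C6–C7 and C9–C10 bonds of ring B are cut together, a [3+3] disconnection into a ring A methylenecyclohexane (C1–C6, C10, C18–C20) and an acyclic α-(silylmethyl) enal (C7–C9, C11, C12, C17).
- Enabling feature: ring B is a 7-oxygenated 8(17)-methylenecyclohexane fused at C5(H)–C10(quaternary, methyl). C7–C8(=C17)–C9 maps onto an enal carrying an allylsilane, and C6–C5–C10 onto an exocyclic alkene whose allylic tertiary C10–H can move to C5, so nucleophilic C6 is followed by electrophilic C10.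
- Forward: ring A comes from (4R,6R)-actinol (methylenation, then OH to Cl with net retention by double inversion); the enal comes from but-3-yn-1-ol; an MeAlCl2 cascade closes ring B; C7 is then adjusted, acetylated, the chain end oxidised and the imide attached.
- Stereochemistry: C2 is the carbinol carbon of actinol; C5 receives the C6–H of actinol by a 1,2-hydride shift; C10 and C9 follow from the chair closure; C7 is set afterwards by axial hydride delivery to the 7-ketone; the (E)-alkene comes from the stabilised ylide.

Key step: step 9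

Remark: decalin compounds are named on the labdane skeleton (C1–C10 ring carbons, C11–C12 chain, C17 exocyclic methylene, C18–C20 methyls), and (4R,6R)-actinol is assumed to be purchasable.

**Step 1**
Reactants: 1 (4R,6R)-4-hydroxy-2,2,6-trimethylcyclohexan-1-one (actinol)
Product: 2 (1R,5R)-3,3,5-trimethyl-4-methylidenecyclohexan-1-ol
Conditions: Zn, CH2Br2, TiCl4, THF, 0 °C (pre-formed reagent); then 1, CH2Cl2, rt
Reagents that add atoms: dibromomethane, BrCBr
Why: The Takai–Lombardo methylenation is non-basic, so the hindered ketone should be methylenated without epimerising the adjacent methyl-bearing centre, the free hydroxyl being carried as its titanium alkoxide.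

**Step 2**
Reactants: 2 (1R,5R)-3,3,5-trimethyl-4-methylidenecyclohexan-1-ol
Product: 3 (1S,5R)-3,3,5-trimethyl-4-methylidenecyclohexyl 4-nitrobenzoate
Conditions: 4-nitrobenzoic acid, PPh3, DIAD, THF, 0 °C to rt
Reagents that add atoms: 4-nitrobenzoic acid, O=C(O)c1ccc(cc1)[N+](=O)[O-]
Why: In the Mitsunobu reaction the carboxylate displaces the alkoxyphosphonium group by SN2 and inverts the carbinol centre (1R to 1S), the trans alcohol being able to place the leaving group axial for an unhindered equatorial attack.

**Step 3**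
Reactants: 3 (1S,5R)-3,3,5-trimethyl-4-methylidenecyclohexyl 4-nitrobenzoate
Product: 4 (1S,5R)-3,3,5-trimethyl-4-methylidenecyclohexan-1-ol
Conditions: K2CO3, MeOH, rt
Reagents that add atoms: none
Why: Base-catalysed transesterification frees the inverted alcohol without touching a stereocentre.

**Step 4**
Reactants: 4 (1S,5R)-3,3,5-trimethyl-4-methylidenecyclohexan-1-ol
Product: 5 (4R,6R)-4-chloro-2,2,6-trimethyl-1-methylidenecyclohexane
Conditions: PPh3, CCl4, MeCN, 60 °C
Reagents that add atoms: tetrachloromethane, ClC(Cl)(Cl)Cl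
Why: In the Appel reaction chloride displaces the alkoxyphosphonium ion with inversion, so the C–Cl bond regains the spatial sense of the C–O bond of actinol (the future C2 of the target), and the equatorial leaving group lacks an antiperiplanar hydrogen for E2.

**Step 5**
Reactants: 6 but-3-yn-1-ol
Product: 7 (but-3-yn-1-yloxy)(tert-butyl)diphenylsilane
Conditions: TBDPSCl, imidazole, CH2Cl2, rt
Reagents that add atoms: tert-butyl(chloro)diphenylsilane, CC(C)(C)[Si](Cl)(c1ccccc1)c1ccccc1
Why: Standard silyl ether formation gives a primary ether robust enough for the Lewis acid of step 9 and removable beside an acetate.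

**Step 6**
Reactants: 7 (but-3-yn-1-yloxy)(tert-butyl)diphenylsilane
Product: 8 5-[(tert-butyldiphenylsilyl)oxy]pent-2-yn-1-ol
Conditions: n-BuLi, THF, −78 °C; (CH2O)n, −78 °C to rt; then H2O
Reagents that add atoms: formaldehyde (as paraformaldehyde), C=O
Why: Addition of the lithium acetylide to formaldehyde is a routine hydroxymethylation of a terminal alkyne.

**Step 7**
Reactants: 8 5-[(tert-butyldiphenylsilyl)oxy]pent-2-yn-1-ol
Product: 9 (2Z)-5-[(tert-butyldiphenylsilyl)oxy]-2-[(trimethylsilyl)methyl]pent-2-en-1-ol
Conditions: Me3SiCH2MgCl (3.5 equiv), CuI (10 mol %), THF, 0 °C to reflux; then H2O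
Reagents that add atoms: (trimethylsilyl)methylmagnesium chloride, C[Si](C)(C)C[Mg]Cl
Why: In the copper-catalysed anti-carbomagnesiation of a propargylic alcohol the magnesium alkoxide directs the silylmethyl group to C2 and magnesium to C3 on opposite faces, so protonolysis should leave CH2OH trans to the chain (the 2Z isomer).

**Step 8**
Reactants: 9 (2Z)-5-[(tert-butyldiphenylsilyl)oxy]-2-[(trimethylsilyl)methyl]pent-2-en-1-ol
Product: 10 (2Z)-5-[(tert-butyldiphenylsilyl)oxy]-2-[(trimethylsilyl)methyl]pent-2-enal
Conditions: MnO2, CH2Cl2, rt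
Reagents that add atoms: none
Why: MnO2 oxidation of the allylic alcohol is neutral, so the allylsilane and the alkene geometry (formyl trans to the chain) should be kept.

**Step 9**
Reactants: 5 (4R,6R)-4-chloro-2,2,6-trimethyl-1-methylidenecyclohexane; 10 (2Z)-5-[(tert-butyldiphenylsilyl)oxy]-2-[(trimethylsilyl)methyl]pent-2-enal
Product: 13 12-[(tert-butyldiphenylsilyl)oxy]-2α-chloro-13,14,15,16-tetranorlabd-8(17)-en-7ξ-ol (both C7 epimers), via C5 carbocation aluminate zwitterion 11 (not isolated), via C10 carbocation aluminate zwitterion 12 (not isolated)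
Conditions: MeAlCl2 (2.2 equiv), CH2Cl2, −78 to −30 °C, 10 added slowly to 5 (1.3 equiv); then H2O
Reagents that add atoms: none
Why: Proposed new method: the MeAlCl2-activated enal 10 is attacked at its carbonyl carbon by the terminal methylene carbon (C6) of 5 (Prins addition, bond C6–C7) to give tertiary cation 11 at C5; with two equivalents of MeAlCl2 the aluminate oxygen should be too weakly basic for ene-type proton loss, so the axial C10–H shifts suprafacially to C5 and the C10 cation 12 is captured 6-endo-trig by the allylsilane (bond C9–C10) with loss of the silyl group to unveil the 8(17)-methylene. The closest known reactions are alkylaluminium-halide-promoted aldehyde–alkene additions whose zwitterions undergo 1,2-hydride shifts, and allylsilane-terminated cation–olefin cyclisations of monocyclic 5(10)-ene precursors to trans-decalins. Ring B should close through a chair transition state on a chair ring A that keeps the C2 chlorine equatorial. C5 is set by the stereospecific hydride shift (5α-H, relayed from C6 of actinol), C10 by entry of C9 on the face vacated by that hydrogen with the C5–C6 tether equatorial (trans fusion, axial methyl), and C9 by the alkene geometry of 10 (C11 equatorial), whereas C7 forms in the intermolecular step without control and is corrected in steps 10 and 11. The step needs 1,2- over 1,4-attack on the enal (favoured by its α-branch and β-alkyl group), hydride shift over proton loss or C4-methyl shift, and 6-endo capture at C10 over 5-endo capture at C5; any proton that is lost is destroyed as methane, so the allylsilane should not be protodesilylated.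

**Step 10**
Reactants: 13 12-[(tert-butyldiphenylsilyl)oxy]-2α-chloro-13,14,15,16-tetranorlabd-8(17)-en-7ξ-ol
Product: 14 12-[(tert-butyldiphenylsilyl)oxy]-2α-chloro-13,14,15,16-tetranorlabd-8(17)-en-7-one
Conditions: DMP, CH2Cl2, 0 °C to rt
Reagents that add atoms: none
Why: Dess–Martin oxidation under near-neutral conditions converges both C7 epimers on one α-methylene ketone without moving the exocyclic alkene into the ring.

**Step 11**
Reactants: 14 12-[(tert-butyldiphenylsilyl)oxy]-2α-chloro-13,14,15,16-tetranorlabd-8(17)-en-7-one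
Product: 15 12-[(tert-butyldiphenylsilyl)oxy]-2α-chloro-13,14,15,16-tetranorlabd-8(17)-en-7β-ol
Conditions: NaBH4, CeCl3·7H2O, MeOH, −78 °C
Reagents that add atoms: none
Why: Luche reduction is 1,2-selective for the enone, and axial delivery of the small hydride on the α face of the rigid trans-decalin should give the equatorial 7β-alcohol.

**Step 12**
Reactants: 15 12-[(tert-butyldiphenylsilyl)oxy]-2α-chloro-13,14,15,16-tetranorlabd-8(17)-en-7β-ol
Product: 16 7β-acetoxy-12-[(tert-butyldiphenylsilyl)oxy]-2α-chloro-13,14,15,16-tetranorlabd-8(17)-ene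
Conditions: Ac2O, pyridine, DMAP (cat.), CH2Cl2, rt
Reagents that add atoms: acetic anhydride, CC(=O)OC(C)=O
Why: DMAP-catalysed acylation of the unhindered equatorial allylic alcohol proceeds with retention at C7.

**Step 13**
Reactants: 16 7β-acetoxy-12-[(tert-butyldiphenylsilyl)oxy]-2α-chloro-13,14,15,16-tetranorlabd-8(17)-ene
Product: 17 7β-acetoxy-2α-chloro-13,14,15,16-tetranorlabd-8(17)-en-12-ol
Conditions: HF·pyridine, THF, 0 °C to rt
Reagents that add atoms: none
Why: Fluoride-driven cleavage of the primary silyl ether under mildly acidic conditions should leave the allylic acetate, the chloride and the exocyclic alkene untouched.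

**Step 14**
Reactants: 17 7β-acetoxy-2α-chloro-13,14,15,16-tetranorlabd-8(17)-en-12-ol
Product: 18 7β-acetoxy-2α-chloro-13,14,15,16-tetranorlabd-8(17)-en-12-al
Conditions: DMP, CH2Cl2, rt
Reagents that add atoms: none
Why: Dess–Martin oxidation stops at the aldehyde and does not disturb the acetate or the remote stereocentres.

**Step 15**
Reactants: 19 maleimide (1H-pyrrole-2,5-dione)
Product: 20 3-(triphenylphosphoranylidene)pyrrolidine-2,5-dione
Conditions: PPh3, acetone, reflux
Reagents that add atoms: triphenylphosphine, c1ccc(cc1)P(c1ccccc1)c1ccccc1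
Why: Conjugate addition of the phosphine to maleimide followed by proton transfer gives the isolable imide-stabilised ylide.

**Step 16**
Reactants: 18 7β-acetoxy-2α-chloro-13,14,15,16-tetranorlabd-8(17)-en-12-al; 20 3-(triphenylphosphoranylidene)pyrrolidine-2,5-dione
Product: 21 target CNP0220384.1, (12E)-7β-acetoxy-2α-chlorolabda-8(17),12-diene-15,16-dicarboximide
Conditions: THF, 60 °C
Reagents that add atoms: none
Why: The Wittig reaction of the stabilised ylide needs no added base and should give the (E)-alkylidene succinimide (C11 anti to the adjacent ring carbonyl), leaving acetate, chloride and exocyclic alkene intact.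

**Compound list**
1 | (4R,6R)-4-hydroxy-2,2,6-trimethylcyclohexan-1-one (actinol) | O=C1C(C)(C)C[C@H](O)C[C@H]1C | starting material
2 | (1R,5R)-3,3,5-trimethyl-4-methylidenecyclohexan-1-ol | C=C1C(C)(C)C[C@H](O)C[C@H]1C | intermediate
3 | (1S,5R)-3,3,5-trimethyl-4-methylidenecyclohexyl 4-nitrobenzoate | C=C1C(C)(C)C[C@@H](OC(=O)c2ccc(cc2)[N+](=O)[O-])C[C@H]1C | intermediate
4 | (1S,5R)-3,3,5-trimethyl-4-methylidenecyclohexan-1-ol | C=C1C(C)(C)C[C@@H](O)C[C@H]1C | intermediate
5 | (4R,6R)-4-chloro-2,2,6-trimethyl-1-methylidenecyclohexane | C=C1C(C)(C)C[C@H](Cl)C[C@H]1C | intermediate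
6 | but-3-yn-1-ol | C#CCCO | starting material
7 | (but-3-yn-1-yloxy)(tert-butyl)diphenylsilane | C#CCCO[Si](c1ccccc1)(c1ccccc1)C(C)(C)C | intermediate
8 | 5-[(tert-butyldiphenylsilyl)oxy]pent-2-yn-1-ol | OCC#CCCO[Si](c1ccccc1)(c1ccccc1)C(C)(C)C | intermediate
9 | (2Z)-5-[(tert-butyldiphenylsilyl)oxy]-2-[(trimethylsilyl)methyl]pent-2-en-1-ol | OC/C(C[Si](C)(C)C)=C/CCO[Si](c1ccccc1)(c1ccccc1)C(C)(C)C | intermediate
10 | (2Z)-5-[(tert-butyldiphenylsilyl)oxy]-2-[(trimethylsilyl)methyl]pent-2-enal | O=C/C(C[Si](C)(C)C)=C/CCO[Si](c1ccccc1)(c1ccccc1)C(C)(C)C | intermediate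
11 | C5 carbocation aluminate zwitterion (after Prins addition, C10–H still in place) | C[Si](C)(C)C/C(=C\CCO[Si](c1ccccc1)(c1ccccc1)C(C)(C)C)C(O[Al-](C)(Cl)Cl)C[C+]1C(C)(C)C[C@H](Cl)C[C@H]1C | intermediate
12 | C10 carbocation aluminate zwitterion (after 1,2-hydride shift, 5α-H) | C[Si](C)(C)C/C(=C\CCO[Si](c1ccccc1)(c1ccccc1)C(C)(C)C)C(O[Al-](C)(Cl)Cl)C[C@H]1C(C)(C)C[C@H](Cl)C[C+]1C | intermediate
13 | 12-[(tert-butyldiphenylsilyl)oxy]-2α-chloro-13,14,15,16-tetranorlabd-8(17)-en-7ξ-ol (C7 unspecified, both epimers) | C=C1C(O)C[C@H]2C(C)(C)C[C@H](Cl)C[C@]2(C)[C@H]1CCO[Si](c1ccccc1)(c1ccccc1)C(C)(C)C | intermediate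
14 | 12-[(tert-butyldiphenylsilyl)oxy]-2α-chloro-13,14,15,16-tetranorlabd-8(17)-en-7-one | C=C1C(=O)C[C@H]2C(C)(C)C[C@H](Cl)C[C@]2(C)[C@H]1CCO[Si](c1ccccc1)(c1ccccc1)C(C)(C)C | intermediate
15 | 12-[(tert-butyldiphenylsilyl)oxy]-2α-chloro-13,14,15,16-tetranorlabd-8(17)-en-7β-ol | C=C1[C@@H](O)C[C@H]2C(C)(C)C[C@H](Cl)C[C@]2(C)[C@H]1CCO[Si](c1ccccc1)(c1ccccc1)C(C)(C)C | intermediate
16 | 7β-acetoxy-12-[(tert-butyldiphenylsilyl)oxy]-2α-chloro-13,14,15,16-tetranorlabd-8(17)-ene | C=C1[C@@H](OC(C)=O)C[C@H]2C(C)(C)C[C@H](Cl)C[C@]2(C)[C@H]1CCO[Si](c1ccccc1)(c1ccccc1)C(C)(C)C | intermediate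
17 | 7β-acetoxy-2α-chloro-13,14,15,16-tetranorlabd-8(17)-en-12-ol | C=C1[C@@H](OC(C)=O)C[C@H]2C(C)(C)C[C@H](Cl)C[C@]2(C)[C@H]1CCO | intermediate
18 | 7β-acetoxy-2α-chloro-13,14,15,16-tetranorlabd-8(17)-en-12-al | C=C1[C@@H](OC(C)=O)C[C@H]2C(C)(C)C[C@H](Cl)C[C@]2(C)[C@H]1CC=O | intermediate
19 | maleimide (1H-pyrrole-2,5-dione) | O=C1C=CC(=O)N1 | starting material
20 | 3-(triphenylphosphoranylidene)pyrrolidine-2,5-dione | O=C1CC(=P(c2ccccc2)(c2ccccc2)c2ccccc2)C(=O)N1 | intermediate
21 | CNP0220384.1, (12E)-7β-acetoxy-2α-chlorolabda-8(17),12-diene-15,16-dicarboximide, (2S,5S,7S,9R,10S) | C=C1[C@@H](OC(C)=O)C[C@H]2C(C)(C)C[C@H](Cl)C[C@]2(C)[C@H]1C/C=C1\CC(=O)NC1=O | target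

**Step count**
Total steps: 16. Longest linear sequence: 11 (steps 1–4, 9–14 and 16; the branch through steps 5–8 is equally long).

**Steps most likely to fail**

Step 9 (proposed new method). Proton loss from the C5 cation to the aluminate oxygen may outrun the 1,2-hydride shift, so that the cascade stops at the monocyclic ene stage. The C7 oxygen may also trap the C10 cation as a bicyclic ether, a C4 methyl may migrate in place of the C10 hydrogen, or the alkene may add in conjugate fashion to the enal. The fallback makes the two bonds one at a time by reactions of known type, sets out from 5 and 10 and comes back at 13. Me2AlCl (1.5 equiv, CH2Cl2, −78 to 0 °C) should promote the ordinary carbonyl-ene reaction, the transferred proton leaving as methane, to give ene adduct F1, a homoallylic alcohol with the tetrasubstituted C5=C10 alkene. F1 would then be closed with SnCl4 (CH2Cl2, −78 °C): the tin-bound hydroxyl acts as the Brønsted acid that protonates C5, and the allylsilane terminates the cation–olefin cyclisation at C10 to give 13.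

Step 4. Substitution may be slow because chloride has to approach the equatorial alkoxyphosphonium carbon syn-axial to a ring methyl, leaving elimination or recovered alcohol. The fallback avoids both inversions, sets out from 2 and comes back at 5. SOCl2 (CH2Cl2, 0 °C) should convert 2 into chlorosulfite F2, and catalytic TiCl4 then collapses it with front-side delivery of chloride, a stereoretentive chlorination known for cyclic secondary alcohols; compounds 3 and 4 are bypassed.

Step 7. Carbometallation of the internal alkynol with the sluggish silylmethyl Grignard reagent may be incomplete or give the regioisomer. The fallback sets out from 8 and comes back at 9. LiAlH4/AlCl3 (THF) trans-hydroalumination places aluminium on C2, and iodine then gives vinyl iodide F3 with the hydroxymethyl group trans to the chain. Kumada coupling of F3 with Me3SiCH2MgCl and Pd(PPh3)4 (THF, rt) proceeds with retention to give 9.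

**Further compounds**
F1 | step 9 | (3Z)-6-[(tert-butyldiphenylsilyl)oxy]-1-[(4R)-4-chloro-2,6,6-trimethylcyclohex-1-en-1-yl]-3-[(trimethylsilyl)methyl]hex-3-en-2-ol (both C2 epimers) | C[Si](C)(C)C/C(=C\CCO[Si](c1ccccc1)(c1ccccc1)C(C)(C)C)C(O)CC1=C(C)C[C@@H](Cl)CC1(C)C
F2 | step 4 | (1R,5R)-3,3,5-trimethyl-4-methylidenecyclohexyl chlorosulfite | C=C1C(C)(C)C[C@H](OS(Cl)=O)C[C@H]1C
F3 | step 7 | (2Z)-5-[(tert-butyldiphenylsilyl)oxy]-2-iodopent-2-en-1-ol | OC/C(I)=C/CCO[Si](c1ccccc1)(c1ccccc1)C(C)(C)C
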